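**Retrosynthetic overview** (elemane numbering: ring C5–C10, lactone O on C6, ester O on C8)
1. Target ⇒ Yamaguchi acylation of the free O8 alcohol 21 with (Z)-2-(silyloxymethyl)but-2-enoic acid 26, then one global desilylation.
2. Both rings are made last, in one flask: the cyclohexane by intramolecular indium Barbier allylation (C6–C7 bond) of the acyclic aldehyde / 2-(bromomethyl)enoate 18, then the trans γ-lactone by lactonisation of the new C6 hydroxyl.
3. 18 ⇒ dialdehyde 14 by vinylalumination at C7 and SN2′ bromination; C7–C9 and the C8 stereocentre come from (S)-solketal.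
4. The C5/C10 pair is set on a temporary γ-butyrolactone template: Rh-catalysed asymmetric 1,4-addition to furan-2(5H)-one (C5), two anti-selective enolate alkylations (quaternary C10), then iBu2AlH/Wittig opening (C10 vinyl, C6 alcohol).

Assumption: the SMILES is read as drawn, i.e. the (3aR,4S,6R,7S,7aR)-elemanolide with a (Z)-2-(hydroxymethyl)but-2-enoate on O8; TBDPSO, TIPSO, TESO, TBSO = tert-butyldiphenyl-, triisopropyl-, triethyl-, tert-butyldimethyl-silyloxy.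

Step 1
Reactants: 1 2-bromoprop-2-en-1-ol
Product: 2 [(2-bromoprop-2-en-1-yl)oxy](tert-butyl)diphenylsilane
Conditions: TBDPSCl, imidazole, DMF, 0 °C to rt
Reagents that add atoms: tert-butyl(chloro)diphenylsilane, CC(C)(C)[Si](Cl)(c1ccccc1)c1ccccc1
Why: Imidazole-mediated silyl ether formation on a primary allylic alcohol gives an acid-stable protecting group for O15; no stereocentre is formed.

Step 2
Reactants: 2 [(2-bromoprop-2-en-1-yl)oxy](tert-butyl)diphenylsilane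
Product: 3 tert-butyldiphenyl{[2-(4,4,5,5-tetramethyl-1,3,2-dioxaborolan-2-yl)prop-2-en-1-yl]oxy}silane
Conditions: B2pin2, PdCl2(PPh3)2 (3 mol %), PPh3 (6 mol %), KOPh, toluene, 50 °C
Reagents that add atoms: bis(pinacolato)diboron, CC1(C)OB(OC1(C)C)B1OC(C)(C)C(C)(C)O1
Why: Miyaura borylation of a 1-alkenyl bromide with the mild base KOPh gives the vinyl boronate without forming a β-silyloxy organolithium or Grignard species; no stereocentre is formed.

Step 3
Reactants: 3 the alkenyl boronate; 4 furan-2(5H)-one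
Product: 5 (4R)-4-[3-(TBDPSO)prop-1-en-2-yl]dihydrofuran-2(3H)-one
Conditions: [Rh(cod)Cl]2 (2.5 mol %), (R)-BINAP (6 mol %), KOH (0.3 equiv), dioxane/H2O 10:1, 50 °C
Reagents that add atoms: none
Why: Hayashi–Miyaura rhodium-catalysed asymmetric 1,4-addition, in which the alkenyl-rhodium/(R)-BINAP species adds to one enantioface of the butenolide and so sets C5 (the 4R centre of 5).

Step 4
Reactants: 6 (S)-solketal, [(4S)-2,2-dimethyl-1,3-dioxolan-4-yl]methanol
Product: 7 [(4R)-2,2-dimethyl-1,3-dioxolan-4-yl]methyl trifluoromethanesulfonate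
Conditions: Tf2O, 2,6-lutidine, CH2Cl2, −78 °C (used crude)
Reagents that add atoms: trifluoromethanesulfonic anhydride, O=S(=O)(OS(=O)(=O)C(F)(F)F)C(F)(F)F
Why: Sulfonylation of the primary alcohol gives a triflate reactive enough for enolate alkylation despite the β-oxygen; the future C8 centre is untouched and only its CIP label changes.

Step 5
Reactants: 5 the (4R)-lactone; 7 the triflate
Product: 8 (3S,4R)-4-[3-(TBDPSO)prop-1-en-2-yl]-3-{[(4S)-2,2-dimethyl-1,3-dioxolan-4-yl]methyl}dihydrofuran-2(3H)-one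
Conditions: LiN(SiMe3)2, THF, −78 °C; then 7, DMPU, −78 to −30 °C
Reagents that add atoms: none
Why: Lactone enolate alkylation (SN2 at the primary triflate) occurs anti to the C4 alkenyl group to give the trans lactone, and this C3 centre is re-enolised in step 6.

Step 6
Reactants: 8 the trans-3,4-disubstituted lactone
Product: 9 (3R,4S)-4-[3-(TBDPSO)prop-1-en-2-yl]-3-{[(4S)-2,2-dimethyl-1,3-dioxolan-4-yl]methyl}-3-[(TIPSO)methyl]dihydrofuran-2(3H)-one
Conditions: LiN(iPr)2, THF/HMPA, −78 °C; then iPr3SiOCH2Cl, −78 to −20 °C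
Reagents that add atoms: (triisopropylsilyloxy)methyl chloride, ClCO[Si](C(C)C)(C(C)C)C(C)C
Why: Second enolate alkylation, in which the chloromethyl ether enters anti to the neighbouring β-alkenyl group and so fixes the quaternary carbon C10 with CH2OTIPS (C14) trans and the dioxolanylmethyl arm (C9) cis to the C5 substituent on the lactone.

Step 7
Reactants: 9 the quaternary lactone
Product: 10 (3R,4S)-4-[3-(TBDPSO)prop-1-en-2-yl]-3-{[(4S)-2,2-dimethyl-1,3-dioxolan-4-yl]methyl}-3-[(TIPSO)methyl]tetrahydrofuran-2-ol (both C2 epimers)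
Conditions: iBu2AlH (1.1 equiv), CH2Cl2, −78 °C; aq. potassium sodium tartrate
Reagents that add atoms: none
Why: Partial hydride reduction of the hindered lactone stops at the lactol because the tetrahedral aluminate survives at −78 °C; the new hemiacetal centre is an inconsequential epimer mixture.

Step 8
Reactants: 10 the lactol
Product: 11 (2S,3R)-2-[3-(TBDPSO)prop-1-en-2-yl]-3-{[(4S)-2,2-dimethyl-1,3-dioxolan-4-yl]methyl}-3-[(TIPSO)methyl]pent-4-en-1-ol
Conditions: Ph3PCH3Br, KOtBu, THF, 0 to 60 °C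
Reagents that add atoms: methyltriphenylphosphonium bromide, C[P+](c1ccccc1)(c1ccccc1)c1ccccc1.[Br-]
Why: Wittig methylenation of the open hydroxy-aldehyde form of the lactol turns the former lactone carbonyl into the C10 vinyl group and frees the C6 primary alcohol without touching a stereocentre.

Step 9
Reactants: 11 the pentenol acetonide
Product: 12 (2S,4R,5S)-5-[3-(TBDPSO)prop-1-en-2-yl]-4-ethenyl-4-[(TIPSO)methyl]hexane-1,2,6-triol
Conditions: AcOH/THF/H2O 3:1:1, 40 °C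
Reagents that add atoms: none
Why: Acid-catalysed acetal hydrolysis removes the terminal acetonide while the bulky primary TBDPS and TIPS ethers are stable to aqueous acetic acid.

Step 10
Reactants: 12 the triol
Product: 13 (2S,4R,5S)-5-[3-(TBDPSO)prop-1-en-2-yl]-4-ethenyl-1,2,6-tris(TESO)-4-[(TIPSO)methyl]hexane
Conditions: Et3SiCl (4 equiv), imidazole, DMF, 0 °C to rt
Reagents that add atoms: chlorotriethylsilane, CC[Si](Cl)(CC)CC
Why: Exhaustive silylation protects O8 as a secondary TES ether and turns both primary alcohols into TES ethers that can be oxidised directly.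

Step 11
Reactants: 13 the tris-TES ether
Product: 14 (2S,4R,5S)-5-[3-(TBDPSO)prop-1-en-2-yl]-4-ethenyl-2-(TESO)-4-[(TIPSO)methyl]hexanedial
Conditions: (COCl)2, DMSO, CH2Cl2, −78 to −30 °C; then iPr2NEt, −78 to −20 °C
Reagents that add atoms: none
Why: Swern oxidation, in which chlorodimethylsulfonium chloride cleaves only the primary TES ethers to alkoxysulfonium salts and hence aldehydes, while low temperature and a hindered base protect the α-centres C5 and C8.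

Step 12
Reactants: 14 the dialdehyde; 15 methyl prop-2-ynoate
Product: 17 methyl (4S,6R,7S)-7-[3-(TBDPSO)prop-1-en-2-yl]-6-ethenyl-3-hydroxy-2-methylidene-8-oxo-4-(TESO)-6-[(TIPSO)methyl]octanoate (both C3 epimers), via vinylalane 16 (not isolated)
Conditions: 15, iBu2AlH, HMPA, THF, 0 °C; then 14 (1.0 equiv), −40 to 0 °C
Reagents that add atoms: none
Why: Hydroalumination of the propiolate gives an α-alumino acrylate (vinylalumination, a Morita–Baylis–Hillman surrogate) that should add to the unhindered, inductively activated α-siloxy aldehyde C7 rather than the neopentyl-like α-branched C6 aldehyde; the new carbinol centre is removed in step 13.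

Step 13
Reactants: 17 the Baylis–Hillman-type alcohol
Product: 18 methyl (2Z,4S,6R,7S)-2-(bromomethyl)-7-[3-(TBDPSO)prop-1-en-2-yl]-6-ethenyl-8-oxo-4-(TESO)-6-[(TIPSO)methyl]oct-2-enoate
Conditions: NBS, Me2S, CH2Cl2, 0 °C to rt
Reagents that add atoms: N-bromosuccinimide, O=C1CCC(=O)N1Br
Why: Corey–Kim-type bromination of the allylic alcohol proceeds with allylic transposition (SN2′) to the (Z)-2-(bromomethyl)enoate, erasing the carbinol centre and leaving the aldehyde untouched.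

Step 14
Reactants: 18 the bromo aldehyde
Product: 20 (3aS,4S,6R,7S,7aR)-7-[3-(TBDPSO)prop-1-en-2-yl]-6-ethenyl-3-methylidene-4-(TESO)-6-[(TIPSO)methyl]hexahydro-1-benzofuran-2(3H)-one, via hydroxy ester 19 (not isolated)
Conditions: indium powder (In), THF/H2O 1:1 (0.005 M), rt; then PPTS (cat.), CH2Cl2, rt
Reagents that add atoms: none
Why: Intramolecular indium Barbier allylation then lactonisation, in which the equilibrating allylindium is expected to close on the C6 aldehyde through a chair-like transition state with the C5 and C8 substituents equatorial, setting C6 and C7 so that O6 and C11 are equatorial and the α-methylene-γ-lactone is trans-fused.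

Step 15
Reactants: 20 the TES-protected lactone
Product: 21 (3aR,4S,6R,7S,7aR)-7-[3-(TBDPSO)prop-1-en-2-yl]-6-ethenyl-4-hydroxy-3-methylidene-6-[(TIPSO)methyl]hexahydro-1-benzofuran-2(3H)-one
Conditions: PPTS, MeOH/CH2Cl2 1:1, 0 °C
Reagents that add atoms: none
Why: Acid-catalysed methanolysis cleaves the secondary TES ether much faster than the bulky primary TIPS and TBDPS ethers, so only O8 is unmasked.

Step 16
Reactants: 22 methyl but-2-ynoate
Product: 24 methyl (2Z)-2-(hydroxymethyl)but-2-enoate, via vinylalane 23 (not isolated)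
Conditions: iBu2AlH, HMPA, THF, 0 °C; then (CH2O)n, 0 °C to rt
Reagents that add atoms: formaldehyde (from paraformaldehyde), C=O
Why: syn-Hydroalumination of the ynoate followed by trapping of the α-alumino enoate with formaldehyde with retention (vinylalumination) places CH3 cis to the ester, which is the (Z)-geometry of the side chain.

Step 17
Reactants: 24 methyl (2Z)-2-(hydroxymethyl)but-2-enoate
Product: 25 methyl (2Z)-2-[(TBSO)methyl]but-2-enoate
Conditions: tBuMe2SiCl, imidazole, CH2Cl2, rt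
Reagents that add atoms: tert-butyl(chloro)dimethylsilane, CC(C)(C)[Si](C)(C)Cl
Why: Silyl ether formation masks the primary hydroxyl so that the acid can be activated later; the alkene geometry is not affected.

Step 18
Reactants: 25 the TBS ether methyl ester
Product: 26 (2Z)-2-[(TBSO)methyl]but-2-enoic acid
Conditions: LiOH, THF/MeOH/H2O, 0 °C to rt; then 1 M HCl to pH 4
Reagents that add atoms: lithium hydroxide, [Li+].[OH-]
Why: Ester saponification under mild conditions leaves the TBS ether and the Z double bond unchanged.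

Step 19
Reactants: 26 the protected acid; 21 the O8 alcohol
Product: 28 (3aR,4S,6R,7S,7aR)-7-[3-(TBDPSO)prop-1-en-2-yl]-6-ethenyl-3-methylidene-2-oxo-6-[(TIPSO)methyl]octahydro-1-benzofuran-4-yl (2Z)-2-[(TBSO)methyl]but-2-enoate, via mixed anhydride 27 (not isolated)
Conditions: 2,4,6-Cl3C6H2COCl, Et3N, toluene, rt; then 21, DMAP, toluene, rt
Reagents that add atoms: none
Why: Yamaguchi esterification, in which the mixed anhydride acylates the hindered equatorial secondary O8 under DMAP catalysis at room temperature to limit Z-to-E isomerisation; no stereocentre is touched.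

Step 20
Reactants: 28 the fully silylated ester
Product: 29 (3aR,4S,6R,7S,7aR)-6-ethenyl-6-(hydroxymethyl)-7-(3-hydroxyprop-1-en-2-yl)-3-methylidene-2-oxooctahydro-1-benzofuran-4-yl (2Z)-2-(hydroxymethyl)but-2-enoate (target CNP0338073.1)
Conditions: HF·pyridine, pyridine, THF, 0 °C to rt
Reagents that add atoms: none
Why: Global fluoride-mediated desilylation removes the TBS, TIPS and TBDPS ethers under non-basic conditions that spare the α-methylene lactone, the ester and all stereocentres.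

**Compound list**
1 | 2-bromoprop-2-en-1-ol | C=C(Br)CO | starting material
2 | [(2-bromoprop-2-en-1-yl)oxy](tert-butyl)diphenylsilane | C=C(Br)CO[Si](c1ccccc1)(c1ccccc1)C(C)(C)C | intermediate
3 | tert-butyldiphenyl{[2-(4,4,5,5-tetramethyl-1,3,2-dioxaborolan-2-yl)prop-2-en-1-yl]oxy}silane | C=C(B1OC(C)(C)C(C)(C)O1)CO[Si](c1ccccc1)(c1ccccc1)C(C)(C)C | intermediate
4 | furan-2(5H)-one | O=C1OCC=C1 | starting material
5 | (4R)-4-[3-(TBDPSO)prop-1-en-2-yl]dihydrofuran-2(3H)-one | O=C1OC[C@@H](C(=C)CO[Si](c2ccccc2)(c2ccccc2)C(C)(C)C)C1 | intermediate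
6 | (S)-solketal, [(4S)-2,2-dimethyl-1,3-dioxolan-4-yl]methanol | OC[C@H]1COC(C)(C)O1 | starting material
7 | [(4R)-2,2-dimethyl-1,3-dioxolan-4-yl]methyl trifluoromethanesulfonate | O=S(=O)(OC[C@H]1COC(C)(C)O1)C(F)(F)F | intermediate
8 | (3S,4R)-4-[3-(TBDPSO)prop-1-en-2-yl]-3-{[(4S)-2,2-dimethyl-1,3-dioxolan-4-yl]methyl}dihydrofuran-2(3H)-one | O=C1OC[C@@H](C(=C)CO[Si](c2ccccc2)(c2ccccc2)C(C)(C)C)[C@@H]1C[C@H]2COC(C)(C)O2 | intermediate
9 | (3R,4S)-4-[3-(TBDPSO)prop-1-en-2-yl]-3-{[(4S)-2,2-dimethyl-1,3-dioxolan-4-yl]methyl}-3-[(TIPSO)methyl]dihydrofuran-2(3H)-one | O=C1OC[C@@H](C(=C)CO[Si](c2ccccc2)(c2ccccc2)C(C)(C)C)[C@@]1(CO[Si](C(C)C)(C(C)C)C(C)C)C[C@H]2COC(C)(C)O2 | intermediate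
10 | (3R,4S)-4-[3-(TBDPSO)prop-1-en-2-yl]-3-{[(4S)-2,2-dimethyl-1,3-dioxolan-4-yl]methyl}-3-[(TIPSO)methyl]tetrahydrofuran-2-ol (both C2 epimers) | OC1OC[C@@H](C(=C)CO[Si](c2ccccc2)(c2ccccc2)C(C)(C)C)[C@@]1(CO[Si](C(C)C)(C(C)C)C(C)C)C[C@H]2COC(C)(C)O2 | intermediate
11 | (2S,3R)-2-[3-(TBDPSO)prop-1-en-2-yl]-3-{[(4S)-2,2-dimethyl-1,3-dioxolan-4-yl]methyl}-3-[(TIPSO)methyl]pent-4-en-1-ol | OC[C@@H](C(=C)CO[Si](c1ccccc1)(c1ccccc1)C(C)(C)C)[C@@](C=C)(CO[Si](C(C)C)(C(C)C)C(C)C)C[C@H]1COC(C)(C)O1 | intermediate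
12 | (2S,4R,5S)-5-[3-(TBDPSO)prop-1-en-2-yl]-4-ethenyl-4-[(TIPSO)methyl]hexane-1,2,6-triol | OC[C@@H](C(=C)CO[Si](c1ccccc1)(c1ccccc1)C(C)(C)C)[C@@](C=C)(CO[Si](C(C)C)(C(C)C)C(C)C)C[C@H](O)CO | intermediate
13 | (2S,4R,5S)-5-[3-(TBDPSO)prop-1-en-2-yl]-4-ethenyl-1,2,6-tris(TESO)-4-[(TIPSO)methyl]hexane | CC[Si](CC)(CC)OC[C@@H](C(=C)CO[Si](c1ccccc1)(c1ccccc1)C(C)(C)C)[C@@](C=C)(CO[Si](C(C)C)(C(C)C)C(C)C)C[C@H](O[Si](CC)(CC)CC)CO[Si](CC)(CC)CC | intermediate
14 | (2S,4R,5S)-5-[3-(TBDPSO)prop-1-en-2-yl]-4-ethenyl-2-(TESO)-4-[(TIPSO)methyl]hexanedial | O=C[C@@H](C(=C)CO[Si](c1ccccc1)(c1ccccc1)C(C)(C)C)[C@@](C=C)(CO[Si](C(C)C)(C(C)C)C(C)C)C[C@H](O[Si](CC)(CC)CC)C=O | intermediate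
15 | methyl prop-2-ynoate | C#CC(=O)OC | starting material
16 | methyl 2-(diisobutylalumanyl)prop-2-enoate | C=C([Al](CC(C)C)CC(C)C)C(=O)OC | intermediate (not isolated)
17 | methyl (4S,6R,7S)-7-[3-(TBDPSO)prop-1-en-2-yl]-6-ethenyl-3-hydroxy-2-methylidene-8-oxo-4-(TESO)-6-[(TIPSO)methyl]octanoate (both C3 epimers) | O=C[C@@H](C(=C)CO[Si](c1ccccc1)(c1ccccc1)C(C)(C)C)[C@@](C=C)(CO[Si](C(C)C)(C(C)C)C(C)C)C[C@H](O[Si](CC)(CC)CC)C(O)C(=C)C(=O)OC | intermediate
18 | methyl (2Z,4S,6R,7S)-2-(bromomethyl)-7-[3-(TBDPSO)prop-1-en-2-yl]-6-ethenyl-8-oxo-4-(TESO)-6-[(TIPSO)methyl]oct-2-enoate | O=C[C@@H](C(=C)CO[Si](c1ccccc1)(c1ccccc1)C(C)(C)C)[C@@](C=C)(CO[Si](C(C)C)(C(C)C)C(C)C)C[C@H](O[Si](CC)(CC)CC)/C=C(\CBr)C(=O)OC | intermediate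
19 | methyl 2-{(1S,2R,3S,4R,6S)-3-[3-(TBDPSO)prop-1-en-2-yl]-4-ethenyl-2-hydroxy-6-(TESO)-4-[(TIPSO)methyl]cyclohexyl}prop-2-enoate | C=C[C@]1(CO[Si](C(C)C)(C(C)C)C(C)C)C[C@H](O[Si](CC)(CC)CC)[C@@H](C(=C)C(=O)OC)[C@H](O)[C@H]1C(=C)CO[Si](c2ccccc2)(c2ccccc2)C(C)(C)C | intermediate (not isolated)
20 | (3aS,4S,6R,7S,7aR)-7-[3-(TBDPSO)prop-1-en-2-yl]-6-ethenyl-3-methylidene-4-(TESO)-6-[(TIPSO)methyl]hexahydro-1-benzofuran-2(3H)-one | C=C[C@]1(CO[Si](C(C)C)(C(C)C)C(C)C)C[C@H](O[Si](CC)(CC)CC)[C@H]2C(=C)C(=O)O[C@@H]2[C@H]1C(=C)CO[Si](c3ccccc3)(c3ccccc3)C(C)(C)C | intermediate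
21 | (3aR,4S,6R,7S,7aR)-7-[3-(TBDPSO)prop-1-en-2-yl]-6-ethenyl-4-hydroxy-3-methylidene-6-[(TIPSO)methyl]hexahydro-1-benzofuran-2(3H)-one | C=C[C@]1(CO[Si](C(C)C)(C(C)C)C(C)C)C[C@H](O)[C@H]2C(=C)C(=O)O[C@@H]2[C@H]1C(=C)CO[Si](c3ccccc3)(c3ccccc3)C(C)(C)C | intermediate
22 | methyl but-2-ynoate | CC#CC(=O)OC | starting material
23 | methyl (2E)-2-(diisobutylalumanyl)but-2-enoate | C/C=C(/[Al](CC(C)C)CC(C)C)C(=O)OC | intermediate (not isolated)
24 | methyl (2Z)-2-(hydroxymethyl)but-2-enoate | C/C=C(/CO)C(=O)OC | intermediate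
25 | methyl (2Z)-2-[(TBSO)methyl]but-2-enoate | C/C=C(/CO[Si](C)(C)C(C)(C)C)C(=O)OC | intermediate
26 | (2Z)-2-[(TBSO)methyl]but-2-enoic acid | C/C=C(/CO[Si](C)(C)C(C)(C)C)C(=O)O | intermediate
27 | (2Z)-2-[(TBSO)methyl]but-2-enoic 2,4,6-trichlorobenzoic anhydride | C/C=C(/CO[Si](C)(C)C(C)(C)C)C(=O)OC(=O)c1c(Cl)cc(Cl)cc1Cl | intermediate (not isolated)
28 | (3aR,4S,6R,7S,7aR)-7-[3-(TBDPSO)prop-1-en-2-yl]-6-ethenyl-3-methylidene-2-oxo-6-[(TIPSO)methyl]octahydro-1-benzofuran-4-yl (2Z)-2-[(TBSO)methyl]but-2-enoate | C=C[C@]1(CO[Si](C(C)C)(C(C)C)C(C)C)C[C@H](OC(=O)/C(=C\C)CO[Si](C)(C)C(C)(C)C)[C@H]2C(=C)C(=O)O[C@@H]2[C@H]1C(=C)CO[Si](c3ccccc3)(c3ccccc3)C(C)(C)C | intermediate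
29 | (3aR,4S,6R,7S,7aR)-6-ethenyl-6-(hydroxymethyl)-7-(3-hydroxyprop-1-en-2-yl)-3-methylidene-2-oxooctahydro-1-benzofuran-4-yl (2Z)-2-(hydroxymethyl)but-2-enoate | C=C[C@]1(CO)C[C@H](OC(=O)/C(=C\C)CO)[C@H]2C(=C)C(=O)O[C@@H]2[C@H]1C(=C)CO | target

**Step count.** Total: 20 steps. Longest linear sequence: 16 steps (1 → 2 → 3 → 5 → 8 → 9 → 10 → 11 → 12 → 13 → 14 → 17 → 18 → 20 → 21 → 28 → 29); the triflate (step 4) and the side-chain acid (steps 16–18) are side branches.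

**Three steps most likely to fail**

Risk 1, step 3 (asymmetric 1,4-addition of an α-branched alkenyl boronate to the sluggish acceptor furanone; conversion or ee may be poor). The fallback replaces catalyst control by auxiliary control with an organocopper nucleophile. It sets out from bromide 2 and returns at lactone 5. Magnesium insertion (Mg, THF, 0 °C) gives [3-(TBDPSO)prop-1-en-2-yl]magnesium bromide F1. Under CuBr·SMe2 catalysis with Me3SiCl at −78 °C, F1 adds to commercial (5S)-5-{[(1S,2R,5S)-menthyl]oxy}furan-2(5H)-one anti to the menthyloxy group and gives the trans acetal lactone (4R,5S)-4-[3-(TBDPSO)prop-1-en-2-yl]-5-(menthyloxy)dihydrofuran-2(3H)-one F2. NaBH4/KOH in aqueous EtOH followed by HCl opens the pseudo-ester, reduces the freed aldehyde and relactonises, releasing menthol and giving 5.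

Risk 2, step 12 (the vinylalane must choose the C7 aldehyde over the C6 aldehyde of dialdehyde 14, and C5 must not epimerise). The fallback differentiates the two termini by protecting-group logic instead of reactivity. It sets out from alcohol 11 and returns at bromo aldehyde 18.
- O6 is protected (NaH, 4-MeOC6H4CH2Cl, Bu4NI, THF) to give the 4-methoxybenzyl (PMB) ether of 11 F3.
- Aqueous AcOH removes the acetonide to give the PMB-protected 1,2-diol F4, and Et3SiCl/imidazole gives the bis-TES ether F5.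
- Swern oxidation now touches only the single primary TES ether and gives the mono-aldehyde F6.
- Vinylalane 16 adds to give the Baylis–Hillman-type alcohol F7, and NBS/Me2S gives the (Z)-allylic bromide F8.
- DDQ (CH2Cl2/pH 7 buffer) removes the PMB group to give the primary alcohol F9, and Dess–Martin periodinane oxidation gives 18.

Risk 3, step 14 (the indium closure may give the cis-fused lactone if the (Z)-allylindium reacts through its own chair without equilibrating).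

Further compounds
F1 | step 3 | [3-(tert-butyldiphenylsilyloxy)prop-1-en-2-yl]magnesium bromide | C=C([Mg]Br)CO[Si](c1ccccc1)(c1ccccc1)C(C)(C)C
F2 | step 3 | (4R,5S)-4-[3-(TBDPSO)prop-1-en-2-yl]-5-{[(1S,2R,5S)-5-methyl-2-(propan-2-yl)cyclohexyl]oxy}dihydrofuran-2(3H)-one | O=C1O[C@H](O[C@H]2C[C@@H](C)CC[C@@H]2C(C)C)[C@@H](C(=C)CO[Si](c3ccccc3)(c3ccccc3)C(C)(C)C)C1
F3 | step 12 | 4-methoxybenzyl ether (at O1) of pentenol 11 | COc1ccc(COC[C@@H](C(=C)CO[Si](c2ccccc2)(c2ccccc2)C(C)(C)C)[C@@](C=C)(CO[Si](C(C)C)(C(C)C)C(C)C)C[C@H]2COC(C)(C)O2)cc1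
F4 | step 12 | (2S,4R,5S)-5-[3-(TBDPSO)prop-1-en-2-yl]-4-ethenyl-6-(4-methoxybenzyloxy)-4-[(TIPSO)methyl]hexane-1,2-diol | COc1ccc(COC[C@@H](C(=C)CO[Si](c2ccccc2)(c2ccccc2)C(C)(C)C)[C@@](C=C)(CO[Si](C(C)C)(C(C)C)C(C)C)C[C@H](O)CO)cc1
F5 | step 12 | (2S,4R,5S)-5-[3-(TBDPSO)prop-1-en-2-yl]-4-ethenyl-6-(4-methoxybenzyloxy)-1,2-bis(TESO)-4-[(TIPSO)methyl]hexane | COc1ccc(COC[C@@H](C(=C)CO[Si](c2ccccc2)(c2ccccc2)C(C)(C)C)[C@@](C=C)(CO[Si](C(C)C)(C(C)C)C(C)C)C[C@H](O[Si](CC)(CC)CC)CO[Si](CC)(CC)CC)cc1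
F6 | step 12 | (2S,4R,5S)-5-[3-(TBDPSO)prop-1-en-2-yl]-4-ethenyl-6-(4-methoxybenzyloxy)-2-(TESO)-4-[(TIPSO)methyl]hexanal | COc1ccc(COC[C@@H](C(=C)CO[Si](c2ccccc2)(c2ccccc2)C(C)(C)C)[C@@](C=C)(CO[Si](C(C)C)(C(C)C)C(C)C)C[C@H](O[Si](CC)(CC)CC)C=O)cc1
F7 | step 12 | methyl (4S,6R,7S)-7-[3-(TBDPSO)prop-1-en-2-yl]-6-ethenyl-3-hydroxy-8-(4-methoxybenzyloxy)-2-methylidene-4-(TESO)-6-[(TIPSO)methyl]octanoate (both C3 epimers) | COc1ccc(COC[C@@H](C(=C)CO[Si](c2ccccc2)(c2ccccc2)C(C)(C)C)[C@@](C=C)(CO[Si](C(C)C)(C(C)C)C(C)C)C[C@H](O[Si](CC)(CC)CC)C(O)C(=C)C(=O)OC)cc1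
F8 | step 12 | methyl (2Z,4S,6R,7S)-2-(bromomethyl)-7-[3-(TBDPSO)prop-1-en-2-yl]-6-ethenyl-8-(4-methoxybenzyloxy)-4-(TESO)-6-[(TIPSO)methyl]oct-2-enoate | COc1ccc(COC[C@@H](C(=C)CO[Si](c2ccccc2)(c2ccccc2)C(C)(C)C)[C@@](C=C)(CO[Si](C(C)C)(C(C)C)C(C)C)C[C@H](O[Si](CC)(CC)CC)/C=C(\CBr)C(=O)OC)cc1
F9 | step 12 | methyl (2Z,4S,6R,7S)-2-(bromomethyl)-7-[3-(TBDPSO)prop-1-en-2-yl]-6-ethenyl-8-hydroxy-4-(TESO)-6-[(TIPSO)methyl]oct-2-enoate | OC[C@@H](C(=C)CO[Si](c1ccccc1)(c1ccccc1)C(C)(C)C)[C@@](C=C)(CO[Si](C(C)C)(C(C)C)C(C)C)C[C@H](O[Si](CC)(CC)CC)/C=C(\CBr)C(=O)OC
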